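**Plan**

1. Locants: oxane ring O1, C2 (acrylic acid), C3, C4, C5 (side chain C1′–C13′), C6. The retrosynthesis cuts, in this order: the acrylate CH2 (ester α‑methylenation); the C3′/C4′ diol (back to a cyclic carbonate, then to the 2,3‑epoxide of farnesol); the C1′–C2′ bond (as an olefin); the ring bond C3–C4 (radical cyclization); the ether bond O1–C6.
2. Forward: an alcohol from 1 and bromoacrylate 3 are joined as an ether; the oxane, the only ring, is closed at C3–C4; the C5 carboxyl group is turned into a sulfone and joined to epoxyfarnesal; carbonate formation, olefin reduction, methylenation and hydrolysis finish the route.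
3. Stereochemistry: C2 is bought with ethyl (S)‑4‑chloro‑3‑hydroxybutanoate; C5 is relayed from C2 during ring closure; C3′ and C4′ are set together by one Sharpless asymmetric epoxidation of (2E,6E)‑farnesol and kept through a palladium‑mediated double inversion; both chain olefins come from farnesol.
4. Enabling feature: C5 bears one exocyclic carbon (C1′) that can be held at the carboxyl level, so C4=C5 can be an acrylate with C4 as its β‑carbon. This acrylate is tied through C6–O1 to C2, whose neighbour C3 can carry a primary radical: a 3‑oxahex‑5‑enyl radical with an ester on C5, which closes 6‑endo.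

Key step: step 3

Remark: 1, 3, 10 and D‑(−)‑diethyl tartrate are taken as commercial; the locants defined in line 1 of the plan are used throughout.

**Route**

Step 1
Reactants: 1 ethyl (3S)-4-chloro-3-hydroxybutanoate
Product: 2 ethyl (3S)-3-hydroxy-4-(phenylselanyl)butanoate
Conditions: PhSeSePh (0.55 equiv), NaBH4, EtOH, 0 °C; then 1, 0 °C → rt
Reagents that add atoms: diphenyl diselenide (c1ccccc1[Se][Se]c1ccccc1)
Why: The selenolate made in the flask displaces the primary chloride (SN2) at the carbon next to the stereocenter, so the C–O stereocenter is untouched, and the selenide is a radical precursor that, unlike a halohydrin, survives the basic etherification that follows.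

Step 2
Reactants: 2 ethyl (3S)-3-hydroxy-4-(phenylselanyl)butanoate; 3 tert-butyl 2-(bromomethyl)prop-2-enoate
Product: 4 ethyl (3S)-3-{[2-(tert-butoxycarbonyl)prop-2-en-1-yl]oxy}-4-(phenylselanyl)butanoate
Conditions: NaN(SiMe3)2 (1.0 equiv), THF, −78 °C; then 3, −78 → −30 °C
Reagents that add atoms: none
Why: Williamson-type O-allylation in which the sodium alkoxide attacks the very reactive 2-(bromomethyl)acrylate by addition–elimination (SN2′, same product as SN2 for this allyl unit) at a temperature where retro-aldol cleavage and β-elimination of the β-hydroxy ester should not compete; no stereocenter is involved.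

Step 3
Reactants: 4 ethyl (3S)-3-{[2-(tert-butoxycarbonyl)prop-2-en-1-yl]oxy}-4-(phenylselanyl)butanoate
Product: 5 tert-butyl (3S,6R)-6-(2-ethoxy-2-oxoethyl)oxane-3-carboxylate
Conditions: Bu3SnH (1.3 equiv) and AIBN (cat.) added slowly, benzene (0.01 M), 80 °C
Reagents that add atoms: none
Why: Bu3Sn• abstracts the PhSe group of 4 to give a primary β-alkoxyalkyl radical at C3, which adds to the unsubstituted terminus C4 of the tethered 2-(alkoxymethyl)acrylate, and the resulting tertiary α-ester radical at C5 is quenched by hydrogen-atom transfer from Bu3SnH. The closest known reaction type is the tin hydride-mediated endo cyclization of hex-5-enyl radicals that carry an ester on the internal olefin carbon, including ethers made from Morita–Baylis–Hillman bromides. The oxane ring closes in the 6-endo-trig mode. The new stereocenter C5 is controlled by the existing center C2: in the chair-like ring radical the CH2CO2Et group on C2 sits equatorial, and the hydrogen atom should arrive along the axial trajectory (which meets no syn-axial hydrogen on the O1 side), leaving the tert-butyl ester equatorial and trans to the C2 substituent. The step needs 6-endo over 5-exo regioselectivity, secured by the ester on C5 (5-exo attack would hit the fully substituted α-carbon and give an unstabilized radical), and cyclization ahead of simple reduction, secured by keeping the stannane concentration low.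

Step 4
Reactants: 5 tert-butyl (3S,6R)-6-(2-ethoxy-2-oxoethyl)oxane-3-carboxylate
Product: 6 (3S,6R)-6-(2-ethoxy-2-oxoethyl)oxane-3-carboxylic acid
Conditions: CF3CO2H, CH2Cl2, 0 °C → rt
Reagents that add atoms: none
Why: Acidolysis of the tert-butyl ester (loss of isobutene) leaves the ethyl ester and the oxane untouched and so tells the two carboxyl groups apart.

Step 5
Reactants: 6 (3S,6R)-6-(2-ethoxy-2-oxoethyl)oxane-3-carboxylic acid
Product: 7 ethyl 2-[(2R,5R)-5-(hydroxymethyl)oxan-2-yl]acetate
Conditions: BH3·SMe2, THF, 0 °C → rt; then H2O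
Reagents that add atoms: none
Why: Borane reduces a free carboxylic acid (through the acyloxyborane) far faster than an ester, so the primary alcohol should form without touching C5 or the ethyl ester.

Step 6
Reactants: 7 ethyl 2-[(2R,5R)-5-(hydroxymethyl)oxan-2-yl]acetate
Product: 8 ethyl 2-[(2R,5S)-5-{[(1-phenyl-1H-tetrazol-5-yl)sulfanyl]methyl}oxan-2-yl]acetate
Conditions: 1-phenyl-1H-tetrazole-5-thiol, PPh3, DIAD, THF, 0 °C → rt
Reagents that add atoms: 1-phenyl-1H-tetrazole-5-thiol (Sc1nnnn1-c1ccccc1)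
Why: Mitsunobu thioetherification of a primary alcohol; the reacting carbon is not stereogenic.

Step 7
Reactants: 8 ethyl 2-[(2R,5S)-5-{[(1-phenyl-1H-tetrazol-5-yl)sulfanyl]methyl}oxan-2-yl]acetate
Product: 9 ethyl 2-[(2R,5S)-5-{[(1-phenyl-1H-tetrazol-5-yl)sulfonyl]methyl}oxan-2-yl]acetate
Conditions: (NH4)6Mo7O24·4H2O (cat.), 30% aq. H2O2, EtOH, 0 °C → rt
Reagents that add atoms: hydrogen peroxide (OO)
Why: Molybdate-catalysed peroxide oxidation of the sulfide to the sulfone, placed before any olefin is present in the molecule.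

Step 8
Reactants: 10 (2E,6E)-3,7,11-trimethyldodeca-2,6,10-trien-1-ol ((2E,6E)-farnesol)
Product: 11 [(2R,3R)-3-[(3E)-4,8-dimethylnona-3,7-dien-1-yl]-3-methyloxiran-2-yl]methanol
Conditions: Ti(OiPr)4 (cat.), D-(−)-diethyl tartrate (cat.), t-BuOOH, 4 Å MS, CH2Cl2, −20 °C
Reagents that add atoms: tert-butyl hydroperoxide (CC(C)(C)OO)
Why: Sharpless asymmetric epoxidation, in which only the allylic-alcohol olefin binds titanium and the D-(−)-tartrate ligand directs oxygen to the face that gives the (2R,3R)-epoxide, so both side-chain stereocenters (C3′ and C4′) are fixed at once from the E geometry.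

Step 9
Reactants: 11 [(2R,3R)-3-[(3E)-4,8-dimethylnona-3,7-dien-1-yl]-3-methyloxiran-2-yl]methanol
Product: 12 (2S,3R)-3-[(3E)-4,8-dimethylnona-3,7-dien-1-yl]-3-methyloxirane-2-carbaldehyde
Conditions: TEMPO (cat.), PhI(OAc)2, CH2Cl2, rt
Reagents that add atoms: none
Why: Oxoammonium-mediated oxidation of the primary alcohol under near-neutral conditions that the epoxide and the trisubstituted olefins tolerate; the α-center is an epoxide carbon and should not epimerize.

Step 10
Reactants: 9 ethyl 2-[(2R,5S)-5-{[(1-phenyl-1H-tetrazol-5-yl)sulfonyl]methyl}oxan-2-yl]acetate; 12 (2S,3R)-3-[(3E)-4,8-dimethylnona-3,7-dien-1-yl]-3-methyloxirane-2-carbaldehyde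
Product: 13 ethyl 2-[(2R,5R)-5-{(E)-2-[(2R,3R)-3-[(3E)-4,8-dimethylnona-3,7-dien-1-yl]-3-methyloxiran-2-yl]ethenyl}oxan-2-yl]acetate
Conditions: KN(SiMe3)2, DME, −60 °C; then 12, −60 °C → rt
Reagents that add atoms: none
Why: Julia–Kocienski olefination (addition, Smiles rearrangement, loss of SO2 and the tetrazololate) should give the E-olefin; the sulfone α-protons are far more acidic than the ester α-protons, and neither C5 nor the epoxide carbons are touched.

Step 11
Reactants: 13 ethyl 2-[(2R,5R)-5-{(E)-2-[(2R,3R)-3-[(3E)-4,8-dimethylnona-3,7-dien-1-yl]-3-methyloxiran-2-yl]ethenyl}oxan-2-yl]acetate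
Product: 14 ethyl 2-[(2R,5R)-5-{(E)-2-[(4R,5R)-5-[(3E)-4,8-dimethylnona-3,7-dien-1-yl]-5-methyl-2-oxo-1,3-dioxolan-4-yl]ethenyl}oxan-2-yl]acetate
Conditions: Pd2(dba)3·CHCl3 (2.5 mol%), P(OiPr)3 (20 mol%), CO2 (1 atm), THF, 0 °C → rt
Reagents that add atoms: carbon dioxide (O=C=O)
Why: Palladium-catalysed CO2 insertion into a vinyl epoxide: zerovalent palladium ionizes the allylic C–O bond with inversion, the tertiary alkoxide captures CO2, and the carbonate oxygen closes the five-membered ring on the allyl terminus with a second inversion, so the secondary C–O bond is re-formed with net retention while the tertiary center is never broken, which turns the epoxide of the E-olefin into the protected diol that a syn-dihydroxylation would have given.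

Step 12
Reactants: 14 ethyl 2-[(2R,5R)-5-{(E)-2-[(4R,5R)-5-[(3E)-4,8-dimethylnona-3,7-dien-1-yl]-5-methyl-2-oxo-1,3-dioxolan-4-yl]ethenyl}oxan-2-yl]acetate
Product: 15 ethyl 2-[(2R,5R)-5-{2-[(4R,5R)-5-[(3E)-4,8-dimethylnona-3,7-dien-1-yl]-5-methyl-2-oxo-1,3-dioxolan-4-yl]ethyl}oxan-2-yl]acetate
Conditions: 2-nitrobenzenesulfonylhydrazide, Et3N, CH2Cl2, rt
Reagents that add atoms: none
Why: Diimide made in the flask transfers H2 in a concerted step and reacts markedly faster with the 1,2-disubstituted olefin than with the two trisubstituted ones, and, unlike H2 over Pd/C, it cannot hydrogenolyse the allylic carbonate.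

Step 13
Reactants: 15 ethyl 2-[(2R,5R)-5-{2-[(4R,5R)-5-[(3E)-4,8-dimethylnona-3,7-dien-1-yl]-5-methyl-2-oxo-1,3-dioxolan-4-yl]ethyl}oxan-2-yl]acetate
Product: 18 ethyl 2-[(2R,5R)-5-{2-[(4R,5R)-5-[(3E)-4,8-dimethylnona-3,7-dien-1-yl]-5-methyl-2-oxo-1,3-dioxolan-4-yl]ethyl}oxan-2-yl]prop-2-enoate, via Mannich base 16 (not isolated), via trimethylammonium iodide 17 (not isolated)
Conditions: LiN(iPr)2, THF, −78 °C; CH2=NMe2+ I−, −78 °C → rt; then MeI, CH2Cl2, rt; then sat. aq. NaHCO3, rt
Reagents that add atoms: N,N-dimethylmethyleneiminium iodide (C=[N+](C)C.[I-]); iodomethane (CI)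
Why: Mannich-type α-methylenation in which the ester enolate is aminomethylated by the iminium salt (16), the amine is quaternized by MeI (17) and trimethylamine, which carries off the methyl group of MeI, is then eliminated (E1cB) to leave the 1,1-disubstituted acrylate; at −78 °C the β-alkoxy ester enolate should not open the ring, and the transient α-center disappears on elimination.

Step 14
Reactants: 18 ethyl 2-[(2R,5R)-5-{2-[(4R,5R)-5-[(3E)-4,8-dimethylnona-3,7-dien-1-yl]-5-methyl-2-oxo-1,3-dioxolan-4-yl]ethyl}oxan-2-yl]prop-2-enoate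
Product: 20 2-[(2R,5S)-5-[(3R,4R,7E)-3,4-dihydroxy-4,8,12-trimethyltrideca-7,11-dien-1-yl]oxan-2-yl]prop-2-enoic acid (CNP0285744.2), via lithium carboxylate 19 (not isolated)
Conditions: LiOH·H2O, THF/H2O, rt; then 1 M HCl, 0 °C, to pH 3–4
Reagents that add atoms: lithium hydroxide ([Li+].[OH-])
Why: Hydroxide saponifies the ethyl ester and opens the cyclic carbonate by attack at the carbonyl carbon, so both C–O bonds of the diol keep their configuration, and the carboxylate formed first shields the acrylate from conjugate addition.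

**Compound list**

1 | ethyl (3S)-4-chloro-3-hydroxybutanoate | CCOC(=O)C[C@H](O)CCl | starting material
2 | ethyl (3S)-3-hydroxy-4-(phenylselanyl)butanoate | CCOC(=O)C[C@H](O)C[Se]c1ccccc1 | intermediate
3 | tert-butyl 2-(bromomethyl)prop-2-enoate | C=C(CBr)C(=O)OC(C)(C)C | starting material
4 | ethyl (3S)-3-{[2-(tert-butoxycarbonyl)prop-2-en-1-yl]oxy}-4-(phenylselanyl)butanoate | CCOC(=O)C[C@H](OCC(=C)C(=O)OC(C)(C)C)C[Se]c1ccccc1 | intermediate
5 | tert-butyl (3S,6R)-6-(2-ethoxy-2-oxoethyl)oxane-3-carboxylate | CCOC(=O)C[C@H]1CC[C@H](C(=O)OC(C)(C)C)CO1 | intermediate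
6 | (3S,6R)-6-(2-ethoxy-2-oxoethyl)oxane-3-carboxylic acid | CCOC(=O)C[C@H]1CC[C@H](C(=O)O)CO1 | intermediate
7 | ethyl 2-[(2R,5R)-5-(hydroxymethyl)oxan-2-yl]acetate | CCOC(=O)C[C@H]1CC[C@H](CO)CO1 | intermediate
8 | ethyl 2-[(2R,5S)-5-{[(1-phenyl-1H-tetrazol-5-yl)sulfanyl]methyl}oxan-2-yl]acetate | CCOC(=O)C[C@H]1CC[C@H](CSc2nnnn2-c2ccccc2)CO1 | intermediate
9 | ethyl 2-[(2R,5S)-5-{[(1-phenyl-1H-tetrazol-5-yl)sulfonyl]methyl}oxan-2-yl]acetate | CCOC(=O)C[C@H]1CC[C@H](CS(=O)(=O)c2nnnn2-c2ccccc2)CO1 | intermediate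
10 | (2E,6E)-3,7,11-trimethyldodeca-2,6,10-trien-1-ol ((2E,6E)-farnesol) | OC/C=C(\C)CC/C=C(\C)CCC=C(C)C | starting material
11 | [(2R,3R)-3-[(3E)-4,8-dimethylnona-3,7-dien-1-yl]-3-methyloxiran-2-yl]methanol | OC[C@H]1O[C@]1(C)CC/C=C(\C)CCC=C(C)C | intermediate
12 | (2S,3R)-3-[(3E)-4,8-dimethylnona-3,7-dien-1-yl]-3-methyloxirane-2-carbaldehyde | O=C[C@H]1O[C@]1(C)CC/C=C(\C)CCC=C(C)C | intermediate
13 | ethyl 2-[(2R,5R)-5-{(E)-2-[(2R,3R)-3-[(3E)-4,8-dimethylnona-3,7-dien-1-yl]-3-methyloxiran-2-yl]ethenyl}oxan-2-yl]acetate | CCOC(=O)C[C@H]1CC[C@H](/C=C/[C@H]2O[C@]2(C)CC/C=C(\C)CCC=C(C)C)CO1 | intermediate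
14 | ethyl 2-[(2R,5R)-5-{(E)-2-[(4R,5R)-5-[(3E)-4,8-dimethylnona-3,7-dien-1-yl]-5-methyl-2-oxo-1,3-dioxolan-4-yl]ethenyl}oxan-2-yl]acetate | CCOC(=O)C[C@H]1CC[C@H](/C=C/[C@H]2OC(=O)O[C@]2(C)CC/C=C(\C)CCC=C(C)C)CO1 | intermediate
15 | ethyl 2-[(2R,5R)-5-{2-[(4R,5R)-5-[(3E)-4,8-dimethylnona-3,7-dien-1-yl]-5-methyl-2-oxo-1,3-dioxolan-4-yl]ethyl}oxan-2-yl]acetate | CCOC(=O)C[C@H]1CC[C@H](CC[C@H]2OC(=O)O[C@]2(C)CC/C=C(\C)CCC=C(C)C)CO1 | intermediate
16 | ethyl 3-(dimethylamino)-2-[(2R,5R)-5-{2-[(4R,5R)-5-[(3E)-4,8-dimethylnona-3,7-dien-1-yl]-5-methyl-2-oxo-1,3-dioxolan-4-yl]ethyl}oxan-2-yl]propanoate (both epimers at propanoate C2) | CCOC(=O)C(CN(C)C)[C@H]1CC[C@H](CC[C@H]2OC(=O)O[C@]2(C)CC/C=C(\C)CCC=C(C)C)CO1 | intermediate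
17 | 3-ethoxy-N,N,N-trimethyl-3-oxo-2-[(2R,5R)-5-{2-[(4R,5R)-5-[(3E)-4,8-dimethylnona-3,7-dien-1-yl]-5-methyl-2-oxo-1,3-dioxolan-4-yl]ethyl}oxan-2-yl]propan-1-aminium iodide | CCOC(=O)C(C[N+](C)(C)C)[C@H]1CC[C@H](CC[C@H]2OC(=O)O[C@]2(C)CC/C=C(\C)CCC=C(C)C)CO1.[I-] | intermediate
18 | ethyl 2-[(2R,5R)-5-{2-[(4R,5R)-5-[(3E)-4,8-dimethylnona-3,7-dien-1-yl]-5-methyl-2-oxo-1,3-dioxolan-4-yl]ethyl}oxan-2-yl]prop-2-enoate | CCOC(=O)C(=C)[C@H]1CC[C@H](CC[C@H]2OC(=O)O[C@]2(C)CC/C=C(\C)CCC=C(C)C)CO1 | intermediate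
19 | lithium 2-[(2R,5S)-5-[(3R,4R,7E)-3,4-dihydroxy-4,8,12-trimethyltrideca-7,11-dien-1-yl]oxan-2-yl]prop-2-enoate | [Li+].[O-]C(=O)C(=C)[C@H]1CC[C@H](CC[C@@H](O)[C@](C)(O)CC/C=C(\C)CCC=C(C)C)CO1 | intermediate
20 | 2-[(2R,5S)-5-[(3R,4R,7E)-3,4-dihydroxy-4,8,12-trimethyltrideca-7,11-dien-1-yl]oxan-2-yl]prop-2-enoic acid (CNP0285744.2) | C=C(C(=O)O)[C@H]1CC[C@H](CC[C@@H](O)[C@](C)(O)CC/C=C(\C)CCC=C(C)C)CO1 | target

**Count and risks**

Total step count: 14. Longest linear sequence: 12 steps (steps 1–7 and 10–14, from 1 to 20); the side-chain branch (steps 8–9) is 2 steps from 10.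

Steps most likely to fail:

Step 3. The hydrogen atom may be delivered to the planar C5 radical from both ring faces, which would erode the trans preference; to a lesser degree the primary radical may be reduced before it cyclizes. The fallback replaces kinetic control at C5 by thermodynamic control. It sets out from 7 as obtained together with its C5 epimer. Oxidation (TEMPO cat., PhI(OAc)2, CH2Cl2) should give the aldehydes ethyl 2-[(2R,5R)-5-formyloxan-2-yl]acetate F1 (cis) and ethyl 2-[(2R,5S)-5-formyloxan-2-yl]acetate F2 (trans). A catalytic amount of DBU in CH2Cl2 should equilibrate F1 through its enolate into the diequatorial F2, under conditions too mild to deprotonate the ester arm. NaBH4 in EtOH at 0 °C then returns the route to 7.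

Step 11. The allylpalladium intermediate may equilibrate (π–σ–π) before the carbonate closes, which would erode the configuration at C3′, or it may lose a β-hydrogen to give a dienol. The fallback reaches net retention without an allyl–metal species. It sets out from 13. Diimide reduction (2-nitrobenzenesulfonylhydrazide, Et3N, CH2Cl2) of the disubstituted olefin should give the saturated epoxide ethyl 2-[(2R,5R)-5-{2-[(2R,3R)-3-[(3E)-4,8-dimethylnona-3,7-dien-1-yl]-3-methyloxiran-2-yl]ethyl}oxan-2-yl]acetate F3. Iodide-catalysed CO2 insertion (CaI2 cat., 18-crown-6 cat., CO2 20 bar, 70 °C) should then open the epoxide at the secondary carbon with inversion, carboxylate the tertiary alkoxide and close the carbonate with a second inversion. The fallback returns to the route at 15.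

Step 12. Excess diimide may also reduce the trisubstituted olefins, or the reduction of the hindered disubstituted olefin may stall. The fallback replaces reagent-controlled selection among the olefins by delivery of hydrogen from a neighbouring hydroxyl group. It sets out from 14. K2CO3 in EtOH at rt should cleave the cyclic carbonate, while the ethyl ester stays an ethyl ester, to give the allylic diol ethyl 2-[(2R,5R)-5-[(1E,3R,4R,7E)-3,4-dihydroxy-4,8,12-trimethyltrideca-1,7,11-trien-1-yl]oxan-2-yl]acetate F4. Hydrogenation with [Rh(nbd)(dppb)]BF4 (cat.) under H2 (about 40 bar) in CH2Cl2 should then give the saturated diol ethyl 2-[(2R,5S)-5-[(3R,4R,7E)-3,4-dihydroxy-4,8,12-trimethyltrideca-7,11-dien-1-yl]oxan-2-yl]acetate F5. In this step the allylic hydroxyl group binds the cationic monovalent rhodium centre and hands hydrogen to the adjacent olefin only, and the high pressure is chosen to outrun isomerization of the allylic alcohol to a ketone. 1,1′-Carbonyldiimidazole with DMAP (cat.) in toluene at 60 °C closes the carbonate again and returns the route to 15.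

**Further compounds**

F1 | step 3 | ethyl 2-[(2R,5R)-5-formyloxan-2-yl]acetate | CCOC(=O)C[C@H]1CC[C@@H](C=O)CO1
F2 | step 3 | ethyl 2-[(2R,5S)-5-formyloxan-2-yl]acetate | CCOC(=O)C[C@H]1CC[C@H](C=O)CO1
F3 | step 11 | ethyl 2-[(2R,5R)-5-{2-[(2R,3R)-3-[(3E)-4,8-dimethylnona-3,7-dien-1-yl]-3-methyloxiran-2-yl]ethyl}oxan-2-yl]acetate | CCOC(=O)C[C@H]1CC[C@H](CC[C@H]2O[C@]2(C)CC/C=C(\C)CCC=C(C)C)CO1
F4 | step 12 | ethyl 2-[(2R,5R)-5-[(1E,3R,4R,7E)-3,4-dihydroxy-4,8,12-trimethyltrideca-1,7,11-trien-1-yl]oxan-2-yl]acetate | CCOC(=O)C[C@H]1CC[C@H](/C=C/[C@@H](O)[C@](C)(O)CC/C=C(\C)CCC=C(C)C)CO1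
F5 | step 12 | ethyl 2-[(2R,5S)-5-[(3R,4R,7E)-3,4-dihydroxy-4,8,12-trimethyltrideca-7,11-dien-1-yl]oxan-2-yl]acetate | CCOC(=O)C[C@H]1CC[C@H](CC[C@@H](O)[C@](C)(O)CC/C=C(\C)CCC=C(C)C)CO1
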